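The oxolane ring (O, C11, C12, C13, C14; chain numbered from the vinyl carbon C1) is disconnected at C14, the carbon that carries the ring oxygen, the oxygenated C13 and the pentyl chain C15–C19. A copper carbenoid generated at C14 next to a C13 ketone is captured by the C11 ether oxygen, and the O-bound pent-1-en-3-yl group then migrates [2,3] to C14. One operation thus forms O–C14 and C14–C15, closes the ring and sets C14 trans to the C11 substituent. The precursor is a malate-derived diazoketone whose C11 oxygen carries the branched pentenyl group and whose C10 oxygen is masked as a bulky silyl ether.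

Key step: step 7

Remark on the chemistry: pent-1-en-3-ol is used as the racemate, so 5–10 are mixtures of epimers at the ether carbon; this centre is destroyed in step 7 and both epimers should converge on 11.

Step 1
Reactants: 1 dimethyl (R)-malate
Product: 2 methyl (3R)-3,4-dihydroxybutanoate
Conditions: BH3·SMe2 (1.0 equiv), NaBH4 (5 mol %), THF, 0 °C → rt; MeOH quench, co-evaporation; crude 2 used at once
Reagents that add atoms: none
Why: Hydroxyl-directed borane reduction (through a five-membered cyclic alkoxyborane, NaBH4-catalysed) should reduce only the ester next to the free hydroxyl and leave the C11 stereocentre untouched.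

Step 2
Reactants: 2 methyl (3R)-3,4-dihydroxybutanoate
Product: 3 methyl (3R)-4-[(tert-butyldiphenylsilyl)oxy]-3-hydroxybutanoate
Conditions: TBDPSCl (1.05 equiv), imidazole, CH2Cl2, −20 → 0 °C
Reagents that add atoms: tert-butyl(chloro)diphenylsilane (TBDPSCl), CC(C)(C)[Si](Cl)(c1ccccc1)c1ccccc1
Why: Silyl ether formation with the bulky TBDPS chloride at low temperature is selective for the primary over the secondary hydroxyl and also blocks lactonisation.

Step 3
Reactants: 4 pent-1-en-3-ol (racemic)
Product: 5 pent-1-en-3-yl 2,2,2-trichloroacetimidate (racemic)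
Conditions: Cl3CCN, DBU (10 mol %), CH2Cl2, 0 °C; short filtration through Et3N-deactivated silica, used at once without heating
Reagents that add atoms: trichloroacetonitrile, ClC(Cl)(Cl)C#N
Why: Base-catalysed addition of an alcohol to trichloroacetonitrile (trichloroacetimidate formation) is a standard preparation, and keeping the product cold avoids its [3,3] (Overman) rearrangement.

Step 4
Reactants: 3 methyl (3R)-4-[(tert-butyldiphenylsilyl)oxy]-3-hydroxybutanoate; 5 pent-1-en-3-yl 2,2,2-trichloroacetimidate
Product: 6 methyl (3R)-4-[(tert-butyldiphenylsilyl)oxy]-3-(pent-1-en-3-yloxy)butanoate (both epimers at the ether carbon)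
Conditions: 5 (2 equiv), TfOH (5 mol %), CH2Cl2/cyclohexane 1:2, 0 °C → rt
Reagents that add atoms: none
Why: Acid-catalysed O-alkylation with a trichloroacetimidate etherifies the secondary hydroxyl without base, so the β-hydroxy ester is spared retro-aldol and elimination, C11 is not involved, and the cold, weakly polar medium should favour ion-pair collapse at the branched carbon.

Step 5
Reactants: 6 methyl (3R)-4-[(tert-butyldiphenylsilyl)oxy]-3-(pent-1-en-3-yloxy)butanoate
Product: 7 (3R)-4-[(tert-butyldiphenylsilyl)oxy]-3-(pent-1-en-3-yloxy)butanoic acid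
Conditions: LiOH·H2O (2 equiv), THF/MeOH/H2O, 0 °C → rt; then 1 M HCl to pH 3–4
Reagents that add atoms: lithium hydroxide (aqueous; its oxygen becomes the carboxyl OH), [Li+].[OH-]
Why: Ester saponification with lithium hydroxide at or below room temperature should leave the TBDPS ether and the allylic ether intact and is mild enough to avoid β-elimination of the alkoxy group.

Step 6
Reactants: 7 (3R)-4-[(tert-butyldiphenylsilyl)oxy]-3-(pent-1-en-3-yloxy)butanoic acid
Product: 9 (4R)-5-[(tert-butyldiphenylsilyl)oxy]-1-diazo-4-(pent-1-en-3-yloxy)pentan-2-one, via isobutyl carbonic mixed anhydride 8 (not isolated)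
Conditions: i-BuOCOCl, Et3N, Et2O, −20 → 0 °C; then CH2N2 (excess, Et2O), 0 °C → rt
Reagents that add atoms: diazomethane, C=[N+]=[N-]
Why: Acylation of diazomethane by a mixed carbonic anhydride (Arndt–Eistert-type diazoketone synthesis) avoids an acid chloride and HCl, which the allylic and silyl ethers would tolerate less well.

Step 7
Reactants: 9 (4R)-5-[(tert-butyldiphenylsilyl)oxy]-1-diazo-4-(pent-1-en-3-yloxy)pentan-2-one
Product: 11 (2S,5R)-5-{[(tert-butyldiphenylsilyl)oxy]methyl}-2-[(2E)-pent-2-en-1-yl]oxolan-3-one, via cyclic oxonium ylide 10 (not isolated)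
Conditions: Cu(acac)2 (10 mol %), THF, reflux, slow addition of 9
Reagents that add atoms: none
Why: The copper catalyst decomposes the diazoketone to an electrophilic carbenoid at C14, a lone pair of the C11 ether oxygen attacks it to give the five-membered oxonium ylide (free or copper-associated), and the pentenyl group then moves from oxygen to C14 by a [2,3]-sigmatropic shift through a five-membered envelope transition state with allylic transposition, which turns the branched ether into the linear pent-2-enyl chain. The closest known reaction type is the copper-catalysed tandem oxonium ylide formation and [2,3] rearrangement of allyl ether diazoketones to 2,5-trans-oxolan-3-ones. The oxolanone ring is closed by O–C14 bond formation at the carbenoid carbon in a five-membered (formally 5-exo) cyclisation. The new C14 stereocentre (S) is controlled by the malate-derived C11 centre: the carbenoid engages the oxygen lone pair that places the O-pentenyl group anti to the pseudo-equatorial silyloxymethyl group, and the suprafacial shift then delivers C15 to the C14 face opposite the C11 substituent. The step needs chemoselectivity for this ylide over cyclopropanation of the vinyl group, C–H insertion and ylide formation at the C10 oxygen, which the acetylacetonate catalyst, the five-membered ring size and the bulk of the TBDPS group should secure, and it needs 2,5-trans selectivity, which the single C11 substituent should secure; the ether-carbon configuration and the alkene geometry do not matter because both are erased by step 8.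

Step 8
Reactants: 11 (2S,5R)-5-{[(tert-butyldiphenylsilyl)oxy]methyl}-2-[(2E)-pent-2-en-1-yl]oxolan-3-one
Product: 12 (2S,5R)-5-{[(tert-butyldiphenylsilyl)oxy]methyl}-2-pentyloxolan-3-one
Conditions: H2 (1 atm), 10 % Pd/C, EtOAc, rt
Reagents that add atoms: none
Why: Heterogeneous catalytic hydrogenation should saturate the disubstituted alkene under neutral conditions without touching the ketone, the silyl ether or the C14 centre, and it must precede introduction of the terminal alkene of the target.

Step 9
Reactants: 12 (2S,5R)-5-{[(tert-butyldiphenylsilyl)oxy]methyl}-2-pentyloxolan-3-one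
Product: 13 (2S,3S,5R)-5-{[(tert-butyldiphenylsilyl)oxy]methyl}-2-pentyloxolan-3-ol
Conditions: L-Selectride (1.2 equiv), THF, −78 °C; then H2O
Reagents that add atoms: none
Why: Diastereoselective ketone reduction with a bulky trialkylborohydride should occur from the ring face opposite the adjacent C14 pentyl group, which gives the 13,14-cis alcohol (13S).

Step 10
Reactants: 13 (2S,3S,5R)-5-{[(tert-butyldiphenylsilyl)oxy]methyl}-2-pentyloxolan-3-ol; 14 palmitoyl chloride
Product: 15 (2S,3S,5R)-5-{[(tert-butyldiphenylsilyl)oxy]methyl}-2-pentyloxolan-3-yl hexadecanoate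
Conditions: 14 (1.2 equiv), pyridine, DMAP (cat.), CH2Cl2, 0 °C → rt
Reagents that add atoms: none
Why: DMAP-catalysed O-acylation with an acid chloride esterifies the only free hydroxyl with retention at C13.

Step 11
Reactants: 15 (2S,3S,5R)-5-{[(tert-butyldiphenylsilyl)oxy]methyl}-2-pentyloxolan-3-yl hexadecanoate
Product: 16 (2S,3S,5R)-5-(hydroxymethyl)-2-pentyloxolan-3-yl hexadecanoate
Conditions: TBAF (1.3 equiv), AcOH (1.5 equiv), THF, 0 °C → rt
Reagents that add atoms: none
Why: Fluoride-mediated desilylation buffered with acetic acid should free the primary alcohol without ester cleavage, and acyl migration is disfavoured because the C13 ester and the C11 hydroxymethyl group lie on opposite ring faces.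

Step 12
Reactants: 16 (2S,3S,5R)-5-(hydroxymethyl)-2-pentyloxolan-3-yl hexadecanoate
Product: 17 (2S,3S,5R)-5-formyl-2-pentyloxolan-3-yl hexadecanoate
Conditions: Dess–Martin periodinane (1.3 equiv), CH2Cl2, 0 °C → rt; Na2S2O3/NaHCO3 work-up; used at once
Reagents that add atoms: none
Why: Dess–Martin oxidation gives the α-alkoxy aldehyde under near-neutral conditions that should neither epimerise C11 nor affect the ester.

Step 13
Reactants: 17 (2S,3S,5R)-5-formyl-2-pentyloxolan-3-yl hexadecanoate; 18 9-bromonon-1-ene
Product: 20 (2S,3S,5R)-5-[(1R)-1-hydroxydec-9-en-1-yl]-2-pentyloxolan-3-yl hexadecanoate (target CNP0186581.1), via non-8-en-1-ylmagnesium bromide 19 (not isolated)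
Conditions: 18, Mg, Et2O, rt (→ 19, 1.3 equiv); added to 17 pre-complexed with MgBr2·OEt2 in CH2Cl2, −78 °C; then H2O
Reagents that add atoms: none
Why: In this chelation-controlled (Cram chelate) Grignard addition magnesium bridges the aldehyde oxygen and the ring oxygen and the nucleophile attacks the chelate face bearing the C11 hydrogen, which gives the threo (10R) carbinol, while at −78 °C the aldehyde should react far faster than the secondary palmitate.

Compound list
1 | dimethyl (R)-malate | COC(=O)C[C@@H](O)C(=O)OC | starting material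
2 | methyl (3R)-3,4-dihydroxybutanoate | COC(=O)C[C@@H](O)CO | intermediate
3 | methyl (3R)-4-[(tert-butyldiphenylsilyl)oxy]-3-hydroxybutanoate | COC(=O)C[C@@H](O)CO[Si](c1ccccc1)(c1ccccc1)C(C)(C)C | intermediate
4 | pent-1-en-3-ol (racemic) | CCC(O)C=C | starting material
5 | pent-1-en-3-yl 2,2,2-trichloroacetimidate (racemic) | CCC(OC(=N)C(Cl)(Cl)Cl)C=C | intermediate
6 | methyl (3R)-4-[(tert-butyldiphenylsilyl)oxy]-3-(pent-1-en-3-yloxy)butanoate (both epimers at the ether carbon) | COC(=O)C[C@@H](OC(CC)C=C)CO[Si](c1ccccc1)(c1ccccc1)C(C)(C)C | intermediate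
7 | (3R)-4-[(tert-butyldiphenylsilyl)oxy]-3-(pent-1-en-3-yloxy)butanoic acid | OC(=O)C[C@@H](OC(CC)C=C)CO[Si](c1ccccc1)(c1ccccc1)C(C)(C)C | intermediate
8 | (3R)-4-[(tert-butyldiphenylsilyl)oxy]-3-(pent-1-en-3-yloxy)butanoic isobutyl carbonic anhydride (not isolated) | CC(C)COC(=O)OC(=O)C[C@@H](OC(CC)C=C)CO[Si](c1ccccc1)(c1ccccc1)C(C)(C)C | intermediate
9 | (4R)-5-[(tert-butyldiphenylsilyl)oxy]-1-diazo-4-(pent-1-en-3-yloxy)pentan-2-one | [N-]=[N+]=CC(=O)C[C@@H](OC(CC)C=C)CO[Si](c1ccccc1)(c1ccccc1)C(C)(C)C | intermediate
10 | (5R)-5-{[(tert-butyldiphenylsilyl)oxy]methyl}-3-oxo-1-(pent-1-en-3-yl)oxolan-1-ium-2-ide, the cyclic oxonium ylide (not isolated) | CC(C)(C)[Si](c1ccccc1)(c1ccccc1)OC[C@H]1CC(=O)[CH-][O+]1C(CC)C=C | intermediate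
11 | (2S,5R)-5-{[(tert-butyldiphenylsilyl)oxy]methyl}-2-[(2E)-pent-2-en-1-yl]oxolan-3-one | CC(C)(C)[Si](c1ccccc1)(c1ccccc1)OC[C@H]1CC(=O)[C@H](C/C=C/CC)O1 | intermediate
12 | (2S,5R)-5-{[(tert-butyldiphenylsilyl)oxy]methyl}-2-pentyloxolan-3-one | CC(C)(C)[Si](c1ccccc1)(c1ccccc1)OC[C@H]1CC(=O)[C@H](CCCCC)O1 | intermediate
13 | (2S,3S,5R)-5-{[(tert-butyldiphenylsilyl)oxy]methyl}-2-pentyloxolan-3-ol | CC(C)(C)[Si](c1ccccc1)(c1ccccc1)OC[C@H]1C[C@H](O)[C@H](CCCCC)O1 | intermediate
14 | palmitoyl chloride (hexadecanoyl chloride) | CCCCCCCCCCCCCCCC(=O)Cl | starting material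
15 | (2S,3S,5R)-5-{[(tert-butyldiphenylsilyl)oxy]methyl}-2-pentyloxolan-3-yl hexadecanoate | CC(C)(C)[Si](c1ccccc1)(c1ccccc1)OC[C@H]1C[C@H](OC(=O)CCCCCCCCCCCCCCC)[C@H](CCCCC)O1 | intermediate
16 | (2S,3S,5R)-5-(hydroxymethyl)-2-pentyloxolan-3-yl hexadecanoate | OC[C@H]1C[C@H](OC(=O)CCCCCCCCCCCCCCC)[C@H](CCCCC)O1 | intermediate
17 | (2S,3S,5R)-5-formyl-2-pentyloxolan-3-yl hexadecanoate | O=C[C@H]1C[C@H](OC(=O)CCCCCCCCCCCCCCC)[C@H](CCCCC)O1 | intermediate
18 | 9-bromonon-1-ene | C=CCCCCCCCBr | starting material
19 | non-8-en-1-ylmagnesium bromide (not isolated) | C=CCCCCCCC[Mg]Br | intermediate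
20 | (2S,3S,5R)-5-[(1R)-1-hydroxydec-9-en-1-yl]-2-pentyloxolan-3-yl hexadecanoate | C=CCCCCCCC[C@@H](O)[C@H]1C[C@H](OC(=O)CCCCCCCCCCCCCCC)[C@H](CCCCC)O1 | target

Total step count: 13. Longest linear sequence: 12 steps (steps 1, 2 and 4–13 from dimethyl (R)-malate); step 3 is a one-step side branch.

Steps most likely to fail

Step 7. The carbenoid or ylide may partition away from the wanted path: loss of 2,5-trans selectivity, a competing [1,2]-shift, cyclopropanation of the vinyl group or C–H insertion, all of which the branching at the migrating carbon may encourage. The fallback sets out from 3 and comes back at 11; it completes the side chain by olefin metathesis instead of carrying it through the rearrangement. Compound 3 is O-allylated with commercial allyl 2,2,2-trichloroacetimidate (TfOH cat.) to methyl (3R)-3-(allyloxy)-4-[(tert-butyldiphenylsilyl)oxy]butanoate F1. Saponification gives (3R)-3-(allyloxy)-4-[(tert-butyldiphenylsilyl)oxy]butanoic acid F2, which is converted through its isobutyl carbonic mixed anhydride F3 and diazomethane into (4R)-4-(allyloxy)-5-[(tert-butyldiphenylsilyl)oxy]-1-diazopentan-2-one F4. Cu(acac)2 in refluxing THF should then give, through the O-allyl oxonium ylide F5, (2S,5R)-2-allyl-5-{[(tert-butyldiphenylsilyl)oxy]methyl}oxolan-3-one F6, the unbranched case in which trans selectivity is best established. Cross-metathesis of F6 with (E)-hex-3-ene (second-generation Grubbs catalyst, CH2Cl2, 40 °C) supplies C17–C19 and should give 11 mixed with its (Z)-isomer F7; step 8 hydrogenates both to 12.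

Step 4. The ion pair formed from the secondary allylic imidate may undergo allylic transposition, so that the alcohol is captured at the primary terminus; the resulting linear pent-2-enyl ether would rearrange to the wrong, branched side chain in step 7. The imidate may also be lost by [3,3] rearrangement to the allylic trichloroacetamide. The fallback sets out from 3 and comes back at 6, using iridium-catalysed branched-selective allylic etherification. The zinc alkoxide of 3 (Et2Zn, THF, 0 °C) is coupled with tert-butyl (2E)-pent-2-en-1-yl carbonate F8, made from (E)-pent-2-en-1-ol and Boc2O, under [Ir(cod)Cl]2/phosphoramidite catalysis. Attack of the alkoxide at the substituted terminus of the π-allyl iridium intermediate should give 6 regioselectively under conditions the ester tolerates; the configuration induced at the ether carbon is irrelevant.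

Step 13. Chelation control may be incomplete, giving poor facial selectivity at C10, and the Grignard reagent may also add to the palmitate carbonyl. The fallback sets out from 17 and comes back at 20, replacing addition-controlled by reduction-controlled stereochemistry. The organocerium reagent from 19 and anhydrous CeCl3 (THF, −78 °C), which discriminates strongly between aldehyde and ester, is added without regard to facial selectivity to give 20 mixed with its C10 epimer (2S,3S,5R)-5-[(1S)-1-hydroxydec-9-en-1-yl]-2-pentyloxolan-3-yl hexadecanoate F9. The mixture is oxidised with Dess–Martin periodinane to (2S,3S,5R)-5-(dec-9-enoyl)-2-pentyloxolan-3-yl hexadecanoate F10. L-Selectride at −78 °C should then reduce the ketone under polar Felkin–Anh control (ring C–O bond anti to the incoming hydride) to the threo alcohol 20.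

Further compounds
F1 | step 7 | methyl (3R)-3-(allyloxy)-4-[(tert-butyldiphenylsilyl)oxy]butanoate | COC(=O)C[C@@H](OCC=C)CO[Si](c1ccccc1)(c1ccccc1)C(C)(C)C
F2 | step 7 | (3R)-3-(allyloxy)-4-[(tert-butyldiphenylsilyl)oxy]butanoic acid | OC(=O)C[C@@H](OCC=C)CO[Si](c1ccccc1)(c1ccccc1)C(C)(C)C
F3 | step 7 | (3R)-3-(allyloxy)-4-[(tert-butyldiphenylsilyl)oxy]butanoic isobutyl carbonic anhydride | CC(C)COC(=O)OC(=O)C[C@@H](OCC=C)CO[Si](c1ccccc1)(c1ccccc1)C(C)(C)C
F4 | step 7 | (4R)-4-(allyloxy)-5-[(tert-butyldiphenylsilyl)oxy]-1-diazopentan-2-one | [N-]=[N+]=CC(=O)C[C@@H](OCC=C)CO[Si](c1ccccc1)(c1ccccc1)C(C)(C)C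
F5 | step 7 | (5R)-1-allyl-5-{[(tert-butyldiphenylsilyl)oxy]methyl}-3-oxooxolan-1-ium-2-ide (O-allyl oxonium ylide) | CC(C)(C)[Si](c1ccccc1)(c1ccccc1)OC[C@H]1CC(=O)[CH-][O+]1CC=C
F6 | step 7 | (2S,5R)-2-allyl-5-{[(tert-butyldiphenylsilyl)oxy]methyl}oxolan-3-one | CC(C)(C)[Si](c1ccccc1)(c1ccccc1)OC[C@H]1CC(=O)[C@H](CC=C)O1
F7 | step 7 | (2S,5R)-5-{[(tert-butyldiphenylsilyl)oxy]methyl}-2-[(2Z)-pent-2-en-1-yl]oxolan-3-one | CC(C)(C)[Si](c1ccccc1)(c1ccccc1)OC[C@H]1CC(=O)[C@H](C/C=C\CC)O1
F8 | step 4 | tert-butyl (2E)-pent-2-en-1-yl carbonate | CC/C=C/COC(=O)OC(C)(C)C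
F9 | step 13 | (2S,3S,5R)-5-[(1S)-1-hydroxydec-9-en-1-yl]-2-pentyloxolan-3-yl hexadecanoate | C=CCCCCCCC[C@H](O)[C@H]1C[C@H](OC(=O)CCCCCCCCCCCCCCC)[C@H](CCCCC)O1
F10 | step 13 | (2S,3S,5R)-5-(dec-9-enoyl)-2-pentyloxolan-3-yl hexadecanoate | C=CCCCCCCCC(=O)[C@H]1C[C@H](OC(=O)CCCCCCCCCCCCCCC)[C@H](CCCCC)O1
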